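The two runs began nearly alike and ended far apart: at 1.04 d theta stood at 39% and epsilon at 35%, but at 5.00 d they stood at 52% and 34%.

| setting | theta | epsilon | flask |
|---|---|---|---|
| starting material | 20 mM | 20 mM | 20 mM |
| free enzyme | 2 µM | 2 µM | 2.0 µM |
| temperature | 30 °C | 36 °C | 30 °C |
| remark | the very flask that is asked about, followed so far | run made earlier |  |
| time |  |  | 8.0 d |

| run | time / d | product / % |
|---|---|---|
| theta | 1.04 | 39 |
| theta | 2.08 | 45 |
| theta | 3.00 | 50 |
| theta | 4.00 | 51 |
| theta | 5.00 | 52 |
| epsilon | 1.04 | 35 |
| epsilon | 2.08 | 34 |
| epsilon | 3.00 | 33 |
| epsilon | 4.00 | 36 |
| epsilon | 5.00 | 34 |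

(scatter of a reading: 2 percentage points)

- south-west: at 8.0 d take out 90% of the product then present, then wait 2.5 d
- north-east: at 8.0 d add free enzyme, 100% of the amount charged, then wait 2.5 d
- south: at 8.0 d raise the temperature by 25 K, then wait 2.5 d
- south-east: change nothing and wait 2.5 d more

- product that was removed still counts
- reactions considered so far: starting material <-> dormant form; free enzyme -> unfolded enzyme; starting material + free enzyme -> product + free enzyme
- additions bring no volume worth counting

- product, in percent of the starting material first charged, at 8.0 d
- the option that brings most further product ("none" if no option brings more than 2 percentage points) (south-west / north-east / south / south-east / none)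
- product present, with what was taken out counted in, in percent of the starting material first charged, after north-east
- product present, with what was taken out counted in, in percent of the starting material first charged, after south

After its first reading, the warmer epsilon run changed by −1 percentage point, which lay within the scatter, while theta gained 13 points. With equal charges and 66.0% of the charge not turned into product, I read epsilon's stop as enzyme lost sooner in the warmth (deactivation).

Theta's early fall looked different. After its first 39%, it gained 6 points by 2.08 d and 5 points by 3.00 d. A steady first-order enzyme loss on a fixed supply would have cut each gain by one factor. The sharp drop followed by a slow tail made me think that the supply the enzyme could reach had thinned within the first day.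

So I carried the late gain G, the product that one full charge of enzyme makes during the wait on that thinned supply, taken from theta's late slope and treating the charge as whole:

G = (52% − 45%) × 2.5 d / (5.00 d − 2.08 d) = 6 points

Repeating theta's last gain once gave me 54.0% at 8.0 d. Fresh enzyme would then reach 60.0%, a gain larger than the margin of 2 points, so I chose north-east. Epsilon's flat tail put the south option at my 54.0% too.

The forecast gave 53%, north-east, 75% for north-east and 53% for south. Its ground for north-east was: “Fresh enzyme should convert about half of the remaining”. We agreed on the choice but differed on its size.

The flask gave 54.7%, north-east, 61.4% after north-east and 54.7% after south.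

    starting material ⇌ dormant form (K = 2.40, k = 0.150 h⁻¹, Ea = 92.0 kJ mol⁻¹, ΔH = −13.0 kJ mol⁻¹)
    free enzyme → unfolded enzyme (k = 0.0100 h⁻¹, Ea = 223 kJ mol⁻¹)
    starting material + free enzyme → product + free enzyme, rate k3*[starting material]^2.5*[free enzyme]/(1 + ([starting material]/Kh3)^2.5) (29.0 mM, k = 13000 M⁻²·⁵ s⁻¹, Ea = 21.0 kJ mol⁻¹)
    (constants at 30 °C)

The north-east option gained 6.7 points and the south-east wait with nothing changed gained 1.1 points, so the fresh charge itself added 5.6 points, against my G of 6 points; at 8.00 d the unconverted part held 13.2% starting material and 32.0% dormant form. The neighbour flask with 0.0050 mM of free enzyme held 2.50 charges. One charge in this flask, with a half-life of 2.9 d and 14.7% left, gave 3.56 d of full-charge working time by 8.00 d. So: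

product ≈ 54.7% + (1.50 × 3.56 d) × 6 points / 2.5 d = 67.5%

That neighbour flask gave 71.2%.

The numbers in the tables stem from a simulated flask with made-up constants.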